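## Structural features

The target is a germacranolide: a ten-membered carbocycle (C1–C10) cis-fused through C7–C8 to an α-methylene-γ-butyrolactone (C11=C13 exocyclic, C12 carbonyl, ring oxygen on C8). The carbocycle carries an E-trisubstituted alkene C1=C10 (C14 methyl on C10), a cis-4,5-epoxide with the C15 methyl on C4 (C3 and C6 on the same side of the oxirane), and acetates on C2 and C6. Five stereocentres are contiguous (C4–C5–C6–C7–C8) and C2 stands alone; the descriptors are 2S,4R,5S,6S,7R,8R. Along the chain O5/O6 are anti (erythro), O6/C11 syn, C11/O8 anti and O6/O8 1,3-anti. Fragile groups are the α-methylene lactone (Michael acceptor), the epoxide facing C1=C10 across the ring (acid-triggered transannular opening), the allylic C2 acetate (ionised by low-valent metals, reduced by hydride reagents), and C7–H whenever C6 or C8 is a carbonyl. The real difficulties are closing the ten-membered ring with E geometry intact and setting the erythro epoxy acetate, which hydroxyl-directed epoxidation of an open-chain Z-allylic alcohol (threo-selective) would not give. The key step exploits that C10 is a methyl-bearing sp2 carbon and C9 a methylene next to oxygenated C8: both can carry iodine, so the alkene geometry is fixed on the open chain and C9–C10 is made between two electrophilic carbons.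

## Logic of the disconnections

34 to 33 and 30: the acetyl–O2 bond and the lactone bond C12–O8 (with the C12 oxidation level) are cut first. The Michael acceptor is thereby removed from all earlier stages. The forward demand is an oxidation that takes the primary allylic C12 hydroxyl in the presence of the secondary C2 hydroxyl, without acid.

30 to 29 and 28: only O–Si and O–benzyl bonds are cut. The forward steps must spare the epoxide and the C6 acetate.

28 to 27: the ring bond C9–C10 is cut. The ten-membered ring becomes an open chain whose six stereocentres and both double-bond geometries are already in place. The forward step must join an alkenyl and an alkyl iodide without losing E geometry and without a fast intramolecular trap for a C9 radical.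

27 to 26, 25 and 24: C9–I goes back to C9–O and the O8 silyl group is removed. This leads to a compound in which O6 (acetate), O8 (free) and O9 (silyl) are already differentiated. The forward demand is selective cleavage of a primary silyl ether beside two secondary ones.

24 to 23: the C8–H bond and the O6–acetyl bond are cut together. One operation sets C8 (1,3-anti to O6) and places the acetate on O6 only. It requires a free C6 hydroxyl next to a C8 ketone.

23 to 21 and 13: the C6–C7 bond is cut. This is the convergent union of the two halves. The forward aldol must be syn (C6/C7) and must attack 13 anti to the epoxide C5–O bond; the erythro O5/O6 relation then follows from the aldehyde.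

13 to 12 and 11: the C6 oxidation level is lowered and the two epoxide C–O bonds are cut. A primary Z-allylic alcohol allows reagent-controlled epoxidation, independent of C2 and C6.

11 back to 1 and 2: the C10–I and C1–H bonds (alkyne), then C4–C15, then C5–C6 (ester carbon), then C2–C3 are cut in turn. Each step adds one small unit; the demands are distal zirconium placement, syn methyl-copper addition held cold, and an enantioselective propargylation that sets C2.

21 to 20, then to 17 and 18, and 17 to 14 and 15: the ketone is taken back to a carbinol, then the C7–C8 bond and one ether bond are cut. All pieces are catalogue compounds and no stereocentre has to be controlled.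

## Other disconnections considered

Alternative 1: the ten-membered ring is traced back to a decalin by adding a transannular C1–C6 bond. In the forward sense the sulfonylhydrazone of the C10 ketone of A1 fragments the C1/C6 epoxide and releases the cyclodecenynone A2. In its favour, the fragmentation is established chemistry for ten-membered cycloalkynones, and the ring is made from a rigid bicycle with no macrocyclisation entropy; on both points it is the better of the two plans. The Z geometry of C4=C5 is fixed by the six-membered ring, which is equal to the chosen plan. Against it, A2 lacks C14 and C13 and has a C6 ketone. The C1≡C10 alkyne must take up methyl and hydrogen in an anti sense with methyl at C10, because syn addition to a ring alkyne gives the Z ring alkene. C6 must be reduced, the lactone methylenated and the alkene epoxidised after the key step. Structurally A2 is much further from 34 than 28 is, and the step count after the key step is higher.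

Alternative 2: the C6–C7 bond is cut and the ring is enlarged to the thirteen-membered allylic ether A3. In the forward sense, tin–lithium exchange at C6 starts a [2,3] shift that forms C6–C7, breaks O–C13 and gives A4. In its favour, ring contraction of thirteen-membered ethers to germacrane-type carbocycles is a known reaction type (better precedent than the chosen closure). The step creates the C6 carbinol, C7 and the exocyclic methylene at once (more stereochemical work per step). A4 keeps C4=C5, so a ring-directed epoxidation with the cis preference of medium-ring allylic alcohols becomes available. Against it, A3 is itself a macrocycle that needs its own ring closure and a defined α-alkoxystannane. The C6 carbanion is allylic as well as α-oxygenated, so competing shifts and loss of Z geometry are possible. The sense of induction at C6/C7 relative to C8 rests on the conformation of a thirteen-membered transition state. In step economy it is equal at best; in stereochemical predictability the chosen plan, which forms no stereocentre at ring closure, is safer.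

Alternative 3: the C1–C2 bond and the C10–methyl bond are cut. In the forward sense, zerovalent nickel with a chiral carbene ligand couples the aldehyde and the terminal alkyne of A5 with a methylzinc donor to give A6. In its favour there are no halides and no radical. One step makes the ring, the C10 methyl, the E alkene (syn addition puts C2 and methyl cis) and the C2 carbinol, which is better in convergence. A5 is easier to reach than 27, and the free C2 hydroxyl of A6 arrives already differentiated (equal or better). Against it, such alkylative ynal cyclisations are known for larger rings, not for ten. C2 would be set by the ligand inside a macrocyclic transition state, whereas the chosen plan sets it early by a known addition. The C2 aldehyde of A5 is β,γ-unsaturated and prone to conjugation, and the retained C4=C5 alkene again needs a late ring epoxidation. Both plans depend on low-valent nickel at the limit of precedent, so the risk at ring closure is about equal.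

Key step: step 17

Assumption (remark on the chemistry): only the carbon skeleton and the C9/C10 diiodide pattern of the ring-closure substrate are kept. C2 carries a silyl ether, since an allylic acetate would be ionised by zerovalent nickel and attacked by Cp2Zr(H)Cl. C6 carries the acetate. C4–C5 is already the cis-epoxide, since a C9 radical 1,5 to a C4=C5 alkene is a hex-5-enyl radical and would cyclise 5-exo before capture. The spatial arrangements of 27 and 28 agree with 34 at every centre.

## Steps

Step 1
Reactants: 1 but-2-ynal; 2 allenylboronic acid pinacol ester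
Product: 3 (S)-hepta-1,5-diyn-4-ol
Conditions: (S)-TRIP (10 mol %), 4 Å MS, toluene, −30 °C
Reagents that add atoms: none
Why: Chiral phosphoric acid-catalysed propargylation (SE2' addition of the allenylboronate through a six-membered transition state); the (S)-catalyst is chosen because its antipode gives (R)-carbinols from aryl aldehydes and the alkynyl group of 1 takes the place of the aryl group, so C2 should form as S.

Step 2
Reactants: 3 (S)-hepta-1,5-diyn-4-ol
Product: 4 (S)-tert-butyl(hepta-1,5-diyn-4-yloxy)dimethylsilane
Conditions: TBSCl, imidazole, DMF, 0 → 23 °C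
Reagents that add atoms: tert-butyldimethylsilyl chloride, CC(C)(C)[Si](C)(C)Cl
Why: Standard silylation of a secondary propargylic alcohol; the bulky group later steers zirconium away from C1.

Step 3
Reactants: 4 (S)-tert-butyl(hepta-1,5-diyn-4-yloxy)dimethylsilane
Product: 6 methyl (S)-5-(tert-butyldimethylsilyloxy)octa-2,6-diynoate, via lithium acetylide 5 (not isolated)
Conditions: n-BuLi, THF, −78 °C; ClCO2Me, −78 → 0 °C
Reagents that add atoms: methyl chloroformate, COC(=O)Cl
Why: Deprotonation of the only terminal alkyne and C-acylation of the acetylide; the internal alkyne and the silyl ether are inert.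

Step 4
Reactants: 6 methyl (S)-5-(tert-butyldimethylsilyloxy)octa-2,6-diynoate
Product: 8 methyl (2Z,5S)-5-(tert-butyldimethylsilyloxy)-3-methyloct-2-en-6-ynoate, via alkenylcuprate 7 (not isolated)
Conditions: Me2CuLi (MeLi, CuI), THF, −78 °C; MeOH, −78 °C; aq NH4Cl
Reagents that add atoms: lithium dimethylcuprate, [Li+].C[Cu-]C
Why: Syn carbocupration of the ynoate and protonation with retention place the new methyl cis to H5, so C3 and C6 are cis (Z); the cold quench prevents equilibration of the alkenylcuprate through its allenolate.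

Step 5
Reactants: 8 methyl (2Z,5S)-5-(tert-butyldimethylsilyloxy)-3-methyloct-2-en-6-ynoate
Product: 9 (2Z,5S)-5-(tert-butyldimethylsilyloxy)-3-methyloct-2-en-6-yn-1-ol
Conditions: DIBAL-H, CH2Cl2, −78 °C; Rochelle salt
Reagents that add atoms: none
Why: 1,2-Reduction of the enoate to the allylic alcohol without change of the Z geometry.

Step 6
Reactants: 9 (2Z,5S)-5-(tert-butyldimethylsilyloxy)-3-methyloct-2-en-6-yn-1-ol
Product: 11 (2Z,5S,6E)-5-(tert-butyldimethylsilyloxy)-7-iodo-3-methylocta-2,6-dien-1-ol, via alkenylzirconocene 10 (not isolated)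
Conditions: Cp2Zr(H)Cl (3 equiv), THF, 23 → 40 °C; I2, THF, 0 °C
Reagents that add atoms: iodine, [I][I]
Why: Hydrozirconation/iodination: syn addition of Zr–H with zirconium on the methyl-bearing carbon (distal to the silyloxy-branched C2), then iodinolysis with retention gives the E-alkenyl iodide; one equivalent is consumed by the hydroxyl and the trisubstituted alkene is inert.

Step 7
Reactants: 11 (2Z,5S,6E)-5-(tert-butyldimethylsilyloxy)-7-iodo-3-methylocta-2,6-dien-1-ol
Product: 12 [(2S,3R)-3-[(2S,3E)-2-(tert-butyldimethylsilyloxy)-4-iodopent-3-en-1-yl]-3-methyloxiran-2-yl]methanol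
Conditions: Ti(OiPr)4 (10 mol %), L-(+)-diethyl tartrate (12 mol %), t-BuOOH, 4 Å MS, CH2Cl2, −20 °C
Reagents that add atoms: tert-butyl hydroperoxide, CC(C)(C)OO
Why: Sharpless asymmetric epoxidation; with the L-(+)-tartrate a Z-3,3-disubstituted allylic alcohol of the nerol pattern should give the (2S,3R)-epoxy alcohol, which is C4 R and C5 S. Reagent control overrides the remote C2 centre, and the iodoalkene has no free allylic hydroxyl.

Step 8
Reactants: 12 [(2S,3R)-3-[(2S,3E)-2-(tert-butyldimethylsilyloxy)-4-iodopent-3-en-1-yl]-3-methyloxiran-2-yl]methanol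
Product: 13 (2R,3R)-3-[(2S,3E)-2-(tert-butyldimethylsilyloxy)-4-iodopent-3-en-1-yl]-3-methyloxirane-2-carbaldehyde
Conditions: Dess–Martin periodinane, NaHCO3, CH2Cl2, 0 → 23 °C
Reagents that add atoms: none
Why: Buffered Dess–Martin oxidation; no base strong enough to epimerise C5 is present (the descriptor at C5 changes by priority only).

Step 9
Reactants: 14 4-methoxybenzyl alcohol; 15 3-chloro-2-(chloromethyl)prop-1-ene
Product: 17 1-[[2-(chloromethyl)prop-2-en-1-yl]oxymethyl]-4-methoxybenzene, via sodium 4-methoxybenzyl oxide 16 (not isolated)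
Conditions: NaH, THF, 0 °C; 15 (3 equiv), Bu4NI (cat.), 0 → 23 °C
Reagents that add atoms: none
Why: Williamson ether synthesis on a symmetrical bis-allylic chloride; the excess of 15 limits double substitution.

Step 10
Reactants: 17 1-[[2-(chloromethyl)prop-2-en-1-yl]oxymethyl]-4-methoxybenzene; 18 (tert-butyldimethylsilyloxy)acetaldehyde
Product: 20 rac-1-(tert-butyldimethylsilyloxy)-4-[(4-methoxybenzyloxy)methyl]pent-4-en-2-ol, via allylzinc chloride 19 (not isolated)
Conditions: Zn dust, NaI (cat.), THF/sat. aq NH4Cl, 0 → 23 °C
Reagents that add atoms: none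
Why: Barbier allylation forms C7–C8 and the 1,1-disubstituted alkene C11=C13; the carbinol centre is racemic and is removed in the next step.

Step 11
Reactants: 20 rac-1-(tert-butyldimethylsilyloxy)-4-[(4-methoxybenzyloxy)methyl]pent-4-en-2-ol
Product: 21 1-(tert-butyldimethylsilyloxy)-4-[(4-methoxybenzyloxy)methyl]pent-4-en-2-one
Conditions: Dess–Martin periodinane, NaHCO3, CH2Cl2, 0 °C
Reagents that add atoms: none
Why: Buffered Dess–Martin oxidation gives the β,γ-unsaturated ketone without moving the alkene into conjugation.

Step 12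
Reactants: 21 1-(tert-butyldimethylsilyloxy)-4-[(4-methoxybenzyloxy)methyl]pent-4-en-2-one; 13 (2R,3R)-3-[(2S,3E)-2-(tert-butyldimethylsilyloxy)-4-iodopent-3-en-1-yl]-3-methyloxirane-2-carbaldehyde
Product: 23 open-chain β-hydroxy ketone (C8 ketone, C9–OTBS, C6–OH, C12–OPMB, 4,5-epoxide, C2–OTBS, E-C10 iodide; C2, C4, C5, C6 and C7 as in 34), via dibutylboron enolate 22 (not isolated)
Conditions: Bu2BOTf, iPr2NEt, CH2Cl2, −78 °C; 13, −78 → −20 °C; pH 7 buffer, MeOH, H2O2, 0 °C
Reagents that add atoms: none
Why: Boron aldol: the more acidic allylic C7 methylene is enolised to the Z(O)-enolate, which reacts through a Zimmerman–Traxler chair to the 6,7-syn adduct. The face of 13 is chosen by the Cornforth/Felkin–Anh preference of an α-oxygenated aldehyde (attack anti to the epoxide C5–O bond), which gives the 5,6-anti (erythro) relation, so C6 and C7 follow from the epoxide of step 7.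

Step 13
Reactants: 23 open-chain β-hydroxy ketone
Product: 24 open-chain C6 acetate with free C8 hydroxyl (C9–OTBS, C12–OPMB, 4,5-epoxide, C2–OTBS, E-C10 iodide; all six centres as in 34)
Conditions: CH3CHO (8 equiv), SmI2 (30 mol %), THF, −10 °C
Reagents that add atoms: acetaldehyde, CC=O
Why: Evans–Tishchenko reduction: the samarium-bound hemiacetal of acetaldehyde on O6 delivers hydride to C8 through a six-membered chair, giving the 1,3-anti C8 carbinol and leaving the acyl group on O6 only.

Step 14
Reactants: 24 open-chain C6 acetate with free C8 hydroxyl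
Product: 25 open-chain C8,C9-bis(tert-butyldimethylsilyl) ether (C6–OAc, C12–OPMB, 4,5-epoxide, C2–OTBS, E-C10 iodide)
Conditions: TBSOTf, 2,6-lutidine, CH2Cl2, −78 °C
Reagents that add atoms: tert-butyldimethylsilyl triflate, CC(C)(C)[Si](C)(C)OS(=O)(=O)C(F)(F)F
Why: Silyl triflate silylation of the hindered C8 hydroxyl at low temperature; this removes the free hydroxyl that could migrate the acetate or open the epoxide.

Step 15
Reactants: 25 open-chain C8,C9-bis(tert-butyldimethylsilyl) ether
Product: 26 open-chain C9 primary alcohol (C8–OTBS, C6–OAc, C12–OPMB, 4,5-epoxide, C2–OTBS, E-C10 iodide)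
Conditions: HF·pyridine, pyridine, THF, 0 °C
Reagents that add atoms: none
Why: Buffered fluoride cleaves the unhindered primary silyl ether much faster than the two secondary ones.

Step 16
Reactants: 26 open-chain C9 primary alcohol
Product: 27 open-chain diiodide (C9 primary iodide, E-C10 alkenyl iodide, C8–OTBS, C7 bearing 3-(4-methoxybenzyloxy)prop-1-en-2-yl, C6–OAc, (4R,5S)-epoxide, C2–OTBS; centres as in 34)
Conditions: I2, PPh3, imidazole, CH2Cl2, 0 °C
Reagents that add atoms: iodine, [I][I]
Why: Appel-type iodination through the alkoxyphosphonium salt and SN2 attack of iodide at the primary carbon; epoxides routinely survive these conditions.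

Step 17
Reactants: 27 open-chain diiodide
Product: 28 (1(10)E)-8-(tert-butyldimethylsilyloxy)-2-(tert-butyldimethylsilyloxy)-6-acetoxy-4,5-epoxy-12-(4-methoxybenzyloxy)germacra-1(10),11(13)-diene (ten-membered ring; centres as in 34)
Conditions: NiBr2(dme) (50 mol %), 4,4'-di-tert-butyl-2,2'-bipyridine (60 mol %), TDAE (3 equiv), DMA, 25 °C, syringe-pump addition of 27 to 2 mM
Reagents that add atoms: none
Why: Proposed new method: zerovalent nickel, formed from NiBr2(dme), the bipyridine and TDAE, inserts into the alkenyl C10–I bond with retention; a univalent nickel species abstracts iodine from C9 and the primary radical is captured by the alkenylnickel, giving a trivalent alkyl(alkenyl)nickel that forms C9–C10 by reductive elimination. The closest known reaction type is the intermolecular nickel-catalysed reductive cross-electrophile coupling of alkenyl halides with alkyl halides; it has not been shown for a ten-membered carbocycle. The ring closes by reductive elimination from an eleven-membered nickelacycle, formally a 10-endo closure at an sp2–sp3 junction with the alkene inside the ring. No stereocentre is formed and the six existing ones are remote from the reacting carbons. The step needs retention of E geometry (inherent in the configurationally stable alkenylnickel made from the E-iodide), cross- over homo-coupling (the sp2 and sp3 C–I bonds are activated by different modes) and ring closure over oligomerisation (slow addition, high dilution). The substrate offers the C9 radical no fast intramolecular trap: C4–C5 is an epoxide and not an alkene, C2 carries no ionisable allylic ester, and the C8 silyloxy group cannot be expelled from a radical. TDAE leaves no Lewis-acidic metal salt that could open the epoxide.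

Step 18
Reactants: 28 protected macrocycle
Product: 29 macrocyclic C12 allylic alcohol (C2–OTBS, C8–OTBS, C6–OAc, 4,5-epoxide)
Conditions: DDQ, CH2Cl2/pH 7 buffer (10:1), 0 °C
Reagents that add atoms: none
Why: Oxidative cleavage of the 4-methoxybenzyl ether (benzylic hydride abstraction, hydrolysis of the oxocarbenium ion); C2 is still silylated, so no allylic alcohol is exposed to the quinone.

Step 19
Reactants: 29 macrocyclic C12 allylic alcohol
Product: 30 macrocyclic triol (C2–OH, C8–OH, C12–OH, C6–OAc, 4,5-epoxide)
Conditions: HF·pyridine, pyridine, THF, 0 → 23 °C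
Reagents that add atoms: none
Why: Buffered fluoride desilylation of the two secondary silyl ethers; the same conditions are routinely used on substrates with trisubstituted epoxides.

Step 20
Reactants: 30 macrocyclic triol
Product: 33 (1(10)E,2S,4R,5S,6S,7R,8R)-6-acetoxy-4,5-epoxy-2-hydroxygermacra-1(10),11(13)-dien-12,8-olide, via hydroxy enal 31 (not isolated), via lactol 32 (not isolated)
Conditions: TEMPO (20 mol %), PhI(OAc)2 (2.5 equiv), CH2Cl2, 23 °C
Reagents that add atoms: none
Why: Oxoammonium-mediated oxidative lactonisation: the primary allylic C12 hydroxyl is oxidised first, O8 closes the five-membered lactol and a second oxidation gives the α-methylene lactone; the secondary C2 hydroxyl reacts much more slowly and O6 is blocked as the acetate.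

Step 21
Reactants: 33 hydroxy lactone
Product: 34 (1(10)E,2S,4R,5S,6S,7R,8R)-2,6-diacetoxy-4,5-epoxygermacra-1(10),11(13)-dien-12,8-olide (CNP0270851.1)
Conditions: Ac2O, pyridine, DMAP (cat.), CH2Cl2, 0 °C
Reagents that add atoms: acetic anhydride, CC(=O)OC(C)=O
Why: Acylation of the remaining secondary allylic hydroxyl with retention at C2; short exposure at 0 °C spares the α-methylene lactone.

## Compound list

1 | but-2-ynal | CC#CC=O | starting material
2 | allenylboronic acid pinacol ester | C=C=CB1OC(C)(C)C(C)(C)O1 | starting material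
3 | (S)-hepta-1,5-diyn-4-ol | C#CC[C@H](O)C#CC | intermediate
4 | (S)-tert-butyl(hepta-1,5-diyn-4-yloxy)dimethylsilane | C#CC[C@H](O[Si](C)(C)C(C)(C)C)C#CC | intermediate
5 | lithium acetylide of 4 | [Li]C#CC[C@H](O[Si](C)(C)C(C)(C)C)C#CC | intermediate
6 | methyl (S)-5-(tert-butyldimethylsilyloxy)octa-2,6-diynoate | COC(=O)C#CC[C@H](O[Si](C)(C)C(C)(C)C)C#CC | intermediate
7 | lithium methyl(alkenyl)cuprate from syn addition to 6 (Cu on C5, cis to the new methyl) | [Li+].COC(=O)/C([Cu-]C)=C(C)\C[C@H](O[Si](C)(C)C(C)(C)C)C#CC | intermediate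
8 | methyl (2Z,5S)-5-(tert-butyldimethylsilyloxy)-3-methyloct-2-en-6-ynoate | COC(=O)/C=C(C)\C[C@H](O[Si](C)(C)C(C)(C)C)C#CC | intermediate
9 | (2Z,5S)-5-(tert-butyldimethylsilyloxy)-3-methyloct-2-en-6-yn-1-ol | OC/C=C(C)\C[C@H](O[Si](C)(C)C(C)(C)C)C#CC | intermediate
10 | E-alkenylzirconocene chloride at C10 (hydroxyl held as zirconocene alkoxide) | Cl[Zr](C1C=CC=C1)(C1C=CC=C1)OC/C=C(C)\C[C@H](O[Si](C)(C)C(C)(C)C)/C=C(C)/[Zr](Cl)(C1C=CC=C1)C1C=CC=C1 | intermediate
11 | (2Z,5S,6E)-5-(tert-butyldimethylsilyloxy)-7-iodo-3-methylocta-2,6-dien-1-ol | OC/C=C(C)\C[C@H](O[Si](C)(C)C(C)(C)C)/C=C(C)/I | intermediate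
12 | [(2S,3R)-3-[(2S,3E)-2-(tert-butyldimethylsilyloxy)-4-iodopent-3-en-1-yl]-3-methyloxiran-2-yl]methanol | OC[C@@H]1O[C@]1(C)C[C@H](O[Si](C)(C)C(C)(C)C)/C=C(C)/I | intermediate
13 | (2R,3R)-3-[(2S,3E)-2-(tert-butyldimethylsilyloxy)-4-iodopent-3-en-1-yl]-3-methyloxirane-2-carbaldehyde | O=C[C@@H]1O[C@]1(C)C[C@H](O[Si](C)(C)C(C)(C)C)/C=C(C)/I | intermediate
14 | 4-methoxybenzyl alcohol | COc1ccc(CO)cc1 | starting material
15 | 3-chloro-2-(chloromethyl)prop-1-ene | C=C(CCl)CCl | starting material
16 | sodium 4-methoxybenzyl oxide | [Na+].COc1ccc(C[O-])cc1 | intermediate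
17 | 1-[[2-(chloromethyl)prop-2-en-1-yl]oxymethyl]-4-methoxybenzene | C=C(CCl)COCc1ccc(OC)cc1 | intermediate
18 | (tert-butyldimethylsilyloxy)acetaldehyde | O=CCO[Si](C)(C)C(C)(C)C | starting material
19 | 2-[(4-methoxybenzyloxy)methyl]allylzinc chloride | C=C(C[Zn]Cl)COCc1ccc(OC)cc1 | intermediate
20 | rac-1-(tert-butyldimethylsilyloxy)-4-[(4-methoxybenzyloxy)methyl]pent-4-en-2-ol | CC(C)(C)[Si](C)(C)OCC(O)CC(=C)COCc1ccc(OC)cc1 | intermediate
21 | 1-(tert-butyldimethylsilyloxy)-4-[(4-methoxybenzyloxy)methyl]pent-4-en-2-one | CC(C)(C)[Si](C)(C)OCC(=O)CC(=C)COCc1ccc(OC)cc1 | intermediate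
22 | Z(O)-dibutylboron enolate of 21 (C7=C8) | CCCCB(CCCC)O/C(CO[Si](C)(C)C(C)(C)C)=C\C(=C)COCc1ccc(OC)cc1 | intermediate
23 | open-chain β-hydroxy ketone: C9–OTBS, C8 ketone, C7 bearing 3-(4-methoxybenzyloxy)prop-1-en-2-yl, C6–OH, (4R,5S)-epoxide, (2S)-OTBS, E-C10 iodide; 6,7-syn, 5,6-anti | CC(C)(C)[Si](C)(C)OCC(=O)[C@@H](C(=C)COCc1ccc(OC)cc1)[C@H](O)[C@@H]2O[C@]2(C)C[C@H](O[Si](C)(C)C(C)(C)C)/C=C(C)/I | intermediate
24 | open-chain C6 acetate with free C8 hydroxyl (6,8-anti), C9–OTBS, otherwise as 23 | CC(C)(C)[Si](C)(C)OC[C@@H](O)[C@@H](C(=C)COCc1ccc(OC)cc1)[C@H](OC(C)=O)[C@@H]2O[C@]2(C)C[C@H](O[Si](C)(C)C(C)(C)C)/C=C(C)/I | intermediate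
25 | open-chain C6 acetate with C8–OTBS and C9–OTBS | CC(C)(C)[Si](C)(C)OC[C@@H](O[Si](C)(C)C(C)(C)C)[C@@H](C(=C)COCc1ccc(OC)cc1)[C@H](OC(C)=O)[C@@H]2O[C@]2(C)C[C@H](O[Si](C)(C)C(C)(C)C)/C=C(C)/I | intermediate
26 | open-chain C9 primary alcohol with C8–OTBS, C6–OAc | OC[C@@H](O[Si](C)(C)C(C)(C)C)[C@@H](C(=C)COCc1ccc(OC)cc1)[C@H](OC(C)=O)[C@@H]2O[C@]2(C)C[C@H](O[Si](C)(C)C(C)(C)C)/C=C(C)/I | intermediate
27 | open-chain diiodide: C9 primary iodide, E-C10 alkenyl iodide, C8–OTBS, C6–OAc, (4R,5S)-cis-epoxide, (2S)-OTBS, C12–OPMB | IC[C@@H](O[Si](C)(C)C(C)(C)C)[C@@H](C(=C)COCc1ccc(OC)cc1)[C@H](OC(C)=O)[C@@H]2O[C@]2(C)C[C@H](O[Si](C)(C)C(C)(C)C)/C=C(C)/I | intermediate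
28 | ten-membered ring: (1(10)E)-2,8-bis(tert-butyldimethylsilyloxy)-6-acetoxy-4,5-epoxy-12-(4-methoxybenzyloxy)germacra-1(10),11(13)-diene, centres as in 34 | C1[C@@H](O[Si](C)(C)C(C)(C)C)[C@@H](C(=C)COCc2ccc(OC)cc2)[C@H](OC(C)=O)[C@@H]3O[C@]3(C)C[C@H](O[Si](C)(C)C(C)(C)C)/C=C(C)/1 | intermediate
29 | macrocyclic C12 allylic alcohol, C2–OTBS, C8–OTBS, C6–OAc | C1[C@@H](O[Si](C)(C)C(C)(C)C)[C@@H](C(=C)CO)[C@H](OC(C)=O)[C@@H]2O[C@]2(C)C[C@H](O[Si](C)(C)C(C)(C)C)/C=C(C)/1 | intermediate
30 | macrocyclic 2,8,12-triol 6-acetate | C1[C@@H](O)[C@@H](C(=C)CO)[C@H](OC(C)=O)[C@@H]2O[C@]2(C)C[C@H](O)/C=C(C)/1 | intermediate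
31 | macrocyclic 2,8-diol with C12 enal | C1[C@@H](O)[C@@H](C(=C)C=O)[C@H](OC(C)=O)[C@@H]2O[C@]2(C)C[C@H](O)/C=C(C)/1 | intermediate
32 | 8,12-lactol (both C12 epimers) with free C2 hydroxyl | C1[C@H]2OC(O)C(=C)[C@H]2[C@H](OC(C)=O)[C@@H]3O[C@]3(C)C[C@H](O)/C=C(C)/1 | intermediate
33 | (1(10)E,2S,4R,5S,6S,7R,8R)-6-acetoxy-4,5-epoxy-2-hydroxygermacra-1(10),11(13)-dien-12,8-olide | C1[C@H]2OC(=O)C(=C)[C@H]2[C@H](OC(C)=O)[C@@H]3O[C@]3(C)C[C@H](O)/C=C(C)/1 | intermediate
34 | (1(10)E,2S,4R,5S,6S,7R,8R)-2,6-diacetoxy-4,5-epoxygermacra-1(10),11(13)-dien-12,8-olide | C=C1C(=O)O[C@@H]2C/C(C)=C/[C@@H](OC(C)=O)C[C@@]3(C)O[C@H]3[C@@H](OC(C)=O)[C@H]12 | target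

## Step count and least certain steps

Total step count: 21. Longest linear sequence: 18 steps (steps 1–8 and 12–21).

Step 17 (key step). The most likely failures are intermolecular coupling to dimers and oligomers, reduction of the C9 radical to a methyl group, or 1,5-hydrogen transfer from the allylic C12 methylene to the C9 radical. All would arise because capture of the radical through a medium-ring nickelacycle is slow. Fallback with known reaction types, closing the same bond by a polar addition and then removing the extra oxygen with regiocontrol from O8: setting out from 24, the C8 hydroxyl is converted with ClCO2Me and pyridine into the methyl carbonate F1. Buffered HF·pyridine frees C9 to give the primary alcohol F2, which is oxidised at once with Dess–Martin periodinane to the aldehyde F3. A Nozaki–Hiyama–Kishi macrocyclisation (CrCl2, catalytic NiCl2, DMSO, high dilution) adds the E-alkenylchromium at C10 to the C9 aldehyde, and the new alkoxide closes onto the neighbouring carbonate to give the macrocyclic allylic cyclic carbonate F4 (either C9 epimer serves). Palladium-catalysed formate hydrogenolysis (Pd2(dba)3, PBu3, HCO2H, Et3N) ionises the allylic C9–O bond with loss of CO2 and delivers hydride to C9, the terminus next to the alkoxide, giving the homoallylic alcohol F5 with C1=C10 in place. Silylation with TBSOTf and 2,6-lutidine comes back to 28.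

Step 12. The likely failures are weak facial discrimination of the aldehyde, enolisation on the silyloxymethyl side, or retro-aldol and C7 epimerisation of the adduct. Fallback: substrate control is replaced by reagent control. The same partners 21 and 13 are joined through the diisopinocampheylboron enolate of the antipode that reinforces the Cornforth sense (matched double stereodifferentiation), leading to the same 23; no new compound arises (F0).

Step 13. The likely failures are retro-aldol before hydride transfer, migration of the acetate from O6 to O8, or opening of the epoxide by the C8 alkoxide on trivalent samarium. Fallback by hydroxyl-directed reduction and diol differentiation: setting out from 23, Me4NBH(OAc)3 in AcOH/MeCN gives the anti-1,3-diol F6. Buffered HF·pyridine gives the triol F7. 2,2-Dimethoxypropane with PPTS ties up the terminal 1,2-diol as the acetonide F8. Ac2O and pyridine give the C6 acetate F9, and aqueous acetic acid frees the diol F10. Double silylation with TBSOTf and 2,6-lutidine comes back to 25.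

Step 20. The likely failures are over-oxidation of the secondary allylic C2 hydroxyl or attack of the free O8 on the epoxide in the acetic acid released. Fallback with oxidation before deprotection: setting out from 29, MnO2 gives the enal F11 and a Pinnick oxidation (NaClO2, NaH2PO4, 2-methyl-2-butene) gives the acrylic acid F12. HF·pyridine then removes both silyl groups, the C8 hydroxy acid lactonises, and the route is rejoined at 33.

## Further compounds

F1 | step 17 | open-chain C8 methyl carbonate of 24 (C9–OTBS, C6–OAc) | CC(C)(C)[Si](C)(C)OC[C@@H](OC(=O)OC)[C@@H](C(=C)COCc1ccc(OC)cc1)[C@H](OC(C)=O)[C@@H]2O[C@]2(C)C[C@H](O[Si](C)(C)C(C)(C)C)/C=C(C)/I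
F2 | step 17 | open-chain C9 primary alcohol with C8 methyl carbonate | OC[C@@H](OC(=O)OC)[C@@H](C(=C)COCc1ccc(OC)cc1)[C@H](OC(C)=O)[C@@H]2O[C@]2(C)C[C@H](O[Si](C)(C)C(C)(C)C)/C=C(C)/I
F3 | step 17 | open-chain C9 aldehyde with C8 methyl carbonate | O=C[C@@H](OC(=O)OC)[C@@H](C(=C)COCc1ccc(OC)cc1)[C@H](OC(C)=O)[C@@H]2O[C@]2(C)C[C@H](O[Si](C)(C)C(C)(C)C)/C=C(C)/I
F4 | step 17 | macrocyclic 8,9-cyclic carbonate (C9 epimers), 1(10)E | O=C1OC2[C@@H](O1)[C@@H](C(=C)COCc3ccc(OC)cc3)[C@H](OC(C)=O)[C@@H]4O[C@]4(C)C[C@H](O[Si](C)(C)C(C)(C)C)/C=C(C)/2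
F5 | step 17 | macrocyclic C8 alcohol (28 without the C8 silyl group) | C1[C@@H](O)[C@@H](C(=C)COCc2ccc(OC)cc2)[C@H](OC(C)=O)[C@@H]3O[C@]3(C)C[C@H](O[Si](C)(C)C(C)(C)C)/C=C(C)/1
F0 | step 12 | none | none
F6 | step 13 | open-chain 6,8-anti diol with C9–OTBS | CC(C)(C)[Si](C)(C)OC[C@@H](O)[C@@H](C(=C)COCc1ccc(OC)cc1)[C@H](O)[C@@H]2O[C@]2(C)C[C@H](O[Si](C)(C)C(C)(C)C)/C=C(C)/I
F7 | step 13 | open-chain 6,8,9-triol | OC[C@@H](O)[C@@H](C(=C)COCc1ccc(OC)cc1)[C@H](O)[C@@H]2O[C@]2(C)C[C@H](O[Si](C)(C)C(C)(C)C)/C=C(C)/I
F8 | step 13 | 8,9-acetonide with free C6 hydroxyl | CC1(C)OC[C@@H](O1)[C@@H](C(=C)COCc2ccc(OC)cc2)[C@H](O)[C@@H]3O[C@]3(C)C[C@H](O[Si](C)(C)C(C)(C)C)/C=C(C)/I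
F9 | step 13 | 8,9-acetonide C6 acetate | CC1(C)OC[C@@H](O1)[C@@H](C(=C)COCc2ccc(OC)cc2)[C@H](OC(C)=O)[C@@H]3O[C@]3(C)C[C@H](O[Si](C)(C)C(C)(C)C)/C=C(C)/I
F10 | step 13 | open-chain 8,9-diol C6 acetate | OC[C@@H](O)[C@@H](C(=C)COCc1ccc(OC)cc1)[C@H](OC(C)=O)[C@@H]2O[C@]2(C)C[C@H](O[Si](C)(C)C(C)(C)C)/C=C(C)/I
F11 | step 20 | macrocyclic C12 enal with C2–OTBS and C8–OTBS | C1[C@@H](O[Si](C)(C)C(C)(C)C)[C@@H](C(=C)C=O)[C@H](OC(C)=O)[C@@H]2O[C@]2(C)C[C@H](O[Si](C)(C)C(C)(C)C)/C=C(C)/1
F12 | step 20 | macrocyclic C12 acrylic acid with C2–OTBS and C8–OTBS | C1[C@@H](O[Si](C)(C)C(C)(C)C)[C@@H](C(=C)C(=O)O)[C@H](OC(C)=O)[C@@H]2O[C@]2(C)C[C@H](O[Si](C)(C)C(C)(C)C)/C=C(C)/1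
A1 | alternative 1 | decalin epoxy ketone (C1–C6 bond, C1/C6 epoxide of either face, C10 ketone, C4=C5 in the six-membered ring) | O=C1C[C@@H](OCOC)[C@@H](CCOCc4ccc(OC)cc4)C2(O3)C=C(C)C[C@H](O[Si](C)(C)C(C)(C)C)C123
A2 | alternative 1 | cyclodec-4Z-en-1(10)-yn-6-one | COc1ccc(COCC[C@@H]2[C@H](OCOC)CC#C[C@@H](O[Si](C)(C)C(C)(C)C)C/C(C)=C\C2=O)cc1
A3 | alternative 2 | thirteen-membered allylic ether with tributylstannyl on C6 (C6 configuration and C7=C11 geometry left open) | CCCC[Sn](CCCC)(CCCC)C1OCC(COCc2ccc(OC)cc2)=C[C@H](O[Si](C)(C)C(C)(C)C)C/C(C)=C/[C@@H](O[Si](CC)(CC)CC)C/C(C)=C\1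
A4 | alternative 2 | cyclodeca-1(10)E,4Z-dien-6-ol with exocyclic C11=C13 | C=C(COCc1ccc(OC)cc1)[C@@H]2[C@H](O[Si](C)(C)C(C)(C)C)C/C(C)=C/[C@@H](O[Si](CC)(CC)CC)C/C(C)=C\[C@H]2O
A5 | alternative 3 | open-chain ynal (C2 aldehyde, terminal C1≡C10 alkyne, Z-C4=C5) | C#CC[C@@H](O[Si](C)(C)C(C)(C)C)[C@@H](C(=C)COCc1ccc(OC)cc1)[C@H](O[Si](CC)(CC)CC)/C=C(C)\CC=O
A6 | alternative 3 | cyclodeca-1(10)E,4Z-dien-2-ol | C=C(COCc1ccc(OC)cc1)[C@@H]2[C@H](O[Si](C)(C)C(C)(C)C)C/C(C)=C/[C@@H](O)C/C(C)=C\[C@H]2O[Si](CC)(CC)CC
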